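Numbering: C1 = quaternary carbinol carbon, C7 = its CH2OBz carbon, C2 = the CH–OBz next to C1, C3=C4 = the ring alkene, C5 = the second CH–OBz, C6 = CH–OH.
Cuts: the three O–benzoyl bonds come off first (O1/O6 masked as an acetonide), then ring bond C2–C3, then C4–C5, last C1–C7. What remains, C2–C1–C6–C5, is the carbon chain of L-tartaric acid.
Enabling feature: in the only carbocycle, the cyclohexene ring, C2 is a secondary allylic carbinol bonded directly to the cis alkene C3=C4 and to the fully substituted C1. The ring can therefore be shut by adding a (Z)-C3 vinyl metal to a C2 aldehyde that has no α-hydrogen.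
Forward order: tartrate acetonide, C7 by enolate hydroxymethylation, C4/C3 by acetylide addition at C5, alkyne to (Z)-vinyl iodide, C2 ester to aldehyde, closure of the only ring. Desilylation, one threefold benzoylation and acetonide hydrolysis finish the route.
Stereochemistry: C6 and the C1–O bond are those of L-tartrate (C1 keeps its sense in the hydroxymethylation and is checked by a cis-fused lactone). C5 comes from Felkin–Anh addition next to C6, and C2 from the ring closure under control of C1.

Key step: step 9

Assumption: the lithium enolate of the tartrate acetonide is taken to accept formaldehyde on the face cis to the neighbouring ester group, so that the two carboxyl carbons stay trans (net retention at C1). Only that epimer can form the lactone of step 2.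

Step 1
Reactants: 1 dimethyl L-tartrate
Product: 2 dimethyl (4R,5R)-2,2-dimethyl-1,3-dioxolane-4,5-dicarboxylate
Conditions: Me2C(OMe)2, TsOH·H2O (cat.), cyclohexane, reflux
Reagents that add atoms: 2,2-dimethoxypropane, COC(C)(C)OC
Why: Acid-catalysed transketalisation of a 1,2-diol is driven by removal of methanol and touches neither stereocentre.

Step 2
Reactants: 2 tartrate acetonide diester; 3 formaldehyde
Product: 6 methyl (3aR,6aR)-2,2-dimethyl-6-oxotetrahydrofuro[3,4-d][1,3]dioxole-3a-carboxylate (cis-fused C7–O–C5 γ-lactone), via lithium enolate 4 (not isolated), via hydroxymethyl diester 5 (not isolated)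
Conditions: LiN(i-Pr)2, THF–DMPU, −78 °C; HCHO (gas, from cracked paraformaldehyde), −78 °C; AcOH; then CSA (cat.), toluene, 40 °C
Reagents that add atoms: formaldehyde (3), C=O
Why: Aldol hydroxymethylation of an ester enolate that survives at −78 °C because its ring C–O bond lies in the nodal plane of the enolate should place C7 cis to the C5 ester, and the γ-lactonisation that follows is open only to this epimer, so it confirms C1, removes the minor epimer and tells the C5 carboxyl from the C2 carboxyl.

Step 3
Reactants: 6 lactone ester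
Product: 7 methyl (3aR,6aR)-6-hydroxy-2,2-dimethyltetrahydrofuro[3,4-d][1,3]dioxole-3a-carboxylate (lactol, both anomers)
Conditions: Sia2BH (freshly made from BH3·SMe2 and 2-methylbut-2-ene), THF, 0 °C to rt; then H2O2, pH 7 buffer, 0 °C
Reagents that add atoms: none
Why: Disiamylborane reduction of a γ-lactone to the lactol, the method used for acylated aldonolactones, stops at the hemiacetal stage and leaves carboxylic esters alone, so the angular C2 ester survives.

Step 4
Reactants: 7 lactol; 8 ethynyltrimethylsilane
Product: 10 methyl (4R,5S)-4-(hydroxymethyl)-5-[(1S)-1-hydroxy-3-(trimethylsilyl)prop-2-yn-1-yl]-2,2-dimethyl-1,3-dioxolane-4-carboxylate, via alkynylmagnesium bromide 9 (not isolated)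
Conditions: 8, EtMgBr, THF, 0 °C to rt; then 7, THF, 0 °C to rt; aq. NH4Cl
Reagents that add atoms: ethynyltrimethylsilane (8), C#C[Si](C)(C)C
Why: Grignard addition to the open hydroxy aldehyde form of an acetonide-fused lactol should proceed anti to the C6–O bond (polar Felkin–Anh model) and give the 5,6-anti, 5S carbinol, as related isopropylidene furanoses do, while the alkynyl Grignard reagent is too sluggish to attack the hindered ester.

Step 5
Reactants: 10 diol
Product: 11 methyl (4R,5S)-4-{[(tert-butyldimethylsilyl)oxy]methyl}-5-[(1S)-1-[(tert-butyldimethylsilyl)oxy]-3-(trimethylsilyl)prop-2-yn-1-yl]-2,2-dimethyl-1,3-dioxolane-4-carboxylate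
Conditions: TBSOTf, 2,6-lutidine, CH2Cl2, 0 °C
Reagents that add atoms: tert-butyldimethylsilyl triflate, CC(C)(C)[Si](C)(C)OS(=O)(=O)C(F)(F)F
Why: Silyl triflate silylation covers O7 and O5 at once; silyl ethers are used because, unlike benzoates, they outlast the hydride reduction of step 8, and a later silyl shift among O2, O5 and O7 would be harmless since all three end as benzoates.

Step 6
Reactants: 11 bis-silyl ether
Product: 12 methyl (4R,5S)-4-{[(tert-butyldimethylsilyl)oxy]methyl}-5-[(1S)-1-[(tert-butyldimethylsilyl)oxy]-3-iodoprop-2-yn-1-yl]-2,2-dimethyl-1,3-dioxolane-4-carboxylate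
Conditions: NIS, AgNO3 (cat.), DMF, rt, dark
Reagents that add atoms: N-iodosuccinimide, O=C1CCC(=O)N1I
Why: Silver-catalysed iododesilylation of an alkynylsilane exchanges C–Si for C–I at C3 directly, so no separate desilylation is needed.

Step 7
Reactants: 12 iodoalkyne
Product: 13 methyl (4R,5S)-4-{[(tert-butyldimethylsilyl)oxy]methyl}-5-[(1S,2Z)-1-[(tert-butyldimethylsilyl)oxy]-3-iodoprop-2-en-1-yl]-2,2-dimethyl-1,3-dioxolane-4-carboxylate
Conditions: 2-nitrobenzenesulfonyl hydrazide, Et3N, THF–i-PrOH, rt
Reagents that add atoms: none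
Why: Diimide reduction of a 1-iodoalkyne delivers both hydrogens to one side of the triple bond in a concerted step, which gives only the Z vinyl iodide and leaves the C–I bond and the ester alone.

Step 8
Reactants: 13 (Z)-vinyl iodide ester
Product: 14 (4R,5S)-4-{[(tert-butyldimethylsilyl)oxy]methyl}-5-[(1S,2Z)-1-[(tert-butyldimethylsilyl)oxy]-3-iodoprop-2-en-1-yl]-2,2-dimethyl-1,3-dioxolane-4-carbaldehyde
Conditions: i-Bu2AlH, CH2Cl2, −78 °C; MeOH, then aq. potassium sodium tartrate
Reagents that add atoms: none
Why: Half-reduction of an α-alkoxy ester with i-Bu2AlH should stop at the aluminium hemiacetal, which is chelated by O1 and shielded by quaternary C1 until the quench, and the aldehyde released cannot epimerise.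

Step 9
Reactants: 14 iodovinyl aldehyde
Product: 16 (3aS,4S,7S,7aS)-7-[(tert-butyldimethylsilyl)oxy]-3a-{[(tert-butyldimethylsilyl)oxy]methyl}-2,2-dimethyl-3a,4,7,7a-tetrahydro-1,3-benzodioxol-4-ol, via vinylchromium dichloride 15 (not isolated)
Conditions: CrCl2 (excess), NiCl2 (cat.), degassed DMSO, rt, high dilution
Reagents that add atoms: none
Why: Zerovalent nickel, made in the flask from NiCl2 by divalent chromium, inserts into the C3–I bond with retention of the Z geometry and hands the vinyl group to trivalent chromium (15), which adds to the C2 aldehyde; the closest known reaction is the intramolecular Nozaki–Hiyama–Kishi coupling of halovinyl aldehydes to polyoxygenated cyclohexenols. The cyclohexene ring closes in a 6-exo-trig mode, C3 attacking the carbonyl carbon while the carbonyl oxygen stays outside the new ring. A trans-fused dioxolane requires O1 and O6 to be equatorial, which sets the forming C2–C3 bond anti to C1–O1 (a built-in polar Felkin–Anh arrangement) and makes the C7 arm axial on the face opposite O1, beside the pseudo-axial O5 silyl ether. C2 is thus controlled by C1: the chromium-bound oxygen should avoid the crowded sector between O1 and the C7 arm and take the pseudo-axial site on the open face of O1, anti to C7, which gives O2 cis to O1. Closure has to beat intermolecular coupling and protonation of 15, which high dilution in dry degassed solvent, the cis alkene and the gauche C2/C5 arrangement on the dioxolane should secure, and it needs attack at the aldehyde only, which the low basicity of organochromium reagents, the missing α-hydrogen at C1 and the inert silyl ethers and acetal provide.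

Step 10
Reactants: 16 cyclohexenol bis-silyl ether
Product: 17 (3aS,4S,7S,7aS)-3a-(hydroxymethyl)-2,2-dimethyl-3a,4,7,7a-tetrahydro-1,3-benzodioxole-4,7-diol
Conditions: Bu4NF, THF, 0 °C to rt
Reagents that add atoms: none
Why: Fluoride cleavage of silyl ethers is orthogonal to acetal and alkene and uncovers exactly the three hydroxyls that carry benzoates in the target.

Step 11
Reactants: 17 triol; 18 benzoyl chloride
Product: 19 [(3aS,4S,7S,7aS)-4,7-bis(benzoyloxy)-2,2-dimethyl-3a,4,7,7a-tetrahydro-1,3-benzodioxol-3a-yl]methyl benzoate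
Conditions: BzCl, pyridine, DMAP (cat.), 0 °C to rt
Reagents that add atoms: benzoyl chloride (18), O=C(Cl)c1ccccc1
Why: DMAP-catalysed acylation takes all free hydroxyls, and because O1 and O6 are tied up in the dioxolane the benzoate pattern arises without any selective acylation.

Step 12
Reactants: 19 tribenzoate acetonide
Product: 20 [(1R,2S,5S,6S)-2,5-bis(benzoyloxy)-1,6-dihydroxycyclohex-3-en-1-yl]methyl benzoate (target)
Conditions: TFA–H2O (9:1), CH2Cl2, 0 °C
Reagents that add atoms: none
Why: Acid hydrolysis of an isopropylidene acetal, speeded here by the strain of the trans ring fusion, should run at 0 °C, where benzoates neither cleave nor migrate and no C–O bond at a stereocentre is broken.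

Compound list
1 | dimethyl L-tartrate, dimethyl (2R,3R)-2,3-dihydroxybutanedioate | COC(=O)[C@H](O)[C@@H](O)C(=O)OC | starting material
2 | dimethyl (4R,5R)-2,2-dimethyl-1,3-dioxolane-4,5-dicarboxylate | COC(=O)[C@@H]1OC(C)(C)O[C@H]1C(=O)OC | intermediate
3 | formaldehyde (monomer from cracked paraformaldehyde) | C=O | starting material
4 | lithium ester enolate of 2 at C1 | COC(O[Li])=C1OC(C)(C)O[C@H]1C(=O)OC | intermediate
5 | dimethyl (4R,5R)-4-(hydroxymethyl)-2,2-dimethyl-1,3-dioxolane-4,5-dicarboxylate (CH2OH cis to the C5 ester) | COC(=O)[C@]1(CO)OC(C)(C)O[C@H]1C(=O)OC | intermediate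
6 | methyl (3aR,6aR)-2,2-dimethyl-6-oxotetrahydrofuro[3,4-d][1,3]dioxole-3a-carboxylate | COC(=O)[C@@]12COC(=O)[C@@H]1OC(C)(C)O2 | intermediate
7 | methyl (3aR,6aR)-6-hydroxy-2,2-dimethyltetrahydrofuro[3,4-d][1,3]dioxole-3a-carboxylate (both anomers) | COC(=O)[C@@]12COC(O)[C@@H]1OC(C)(C)O2 | intermediate
8 | ethynyltrimethylsilane | C#C[Si](C)(C)C | starting material
9 | [(trimethylsilyl)ethynyl]magnesium bromide | C[Si](C)(C)C#C[Mg]Br | intermediate
10 | methyl (4R,5S)-4-(hydroxymethyl)-5-[(1S)-1-hydroxy-3-(trimethylsilyl)prop-2-yn-1-yl]-2,2-dimethyl-1,3-dioxolane-4-carboxylate | COC(=O)[C@]1(CO)OC(C)(C)O[C@H]1[C@@H](O)C#C[Si](C)(C)C | intermediate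
11 | O5,O7-bis(tert-butyldimethylsilyl) ether of 10 | COC(=O)[C@]1(CO[Si](C)(C)C(C)(C)C)OC(C)(C)O[C@H]1[C@@H](O[Si](C)(C)C(C)(C)C)C#C[Si](C)(C)C | intermediate
12 | iodoalkyne, C3–I in place of C3–SiMe3 of 11 | COC(=O)[C@]1(CO[Si](C)(C)C(C)(C)C)OC(C)(C)O[C@H]1[C@@H](O[Si](C)(C)C(C)(C)C)C#CI | intermediate
13 | (Z)-vinyl iodide methyl ester | COC(=O)[C@]1(CO[Si](C)(C)C(C)(C)C)OC(C)(C)O[C@H]1[C@@H](O[Si](C)(C)C(C)(C)C)/C=C\I | intermediate
14 | (Z)-iodovinyl aldehyde, precursor of the key step | O=C[C@]1(CO[Si](C)(C)C(C)(C)C)OC(C)(C)O[C@H]1[C@@H](O[Si](C)(C)C(C)(C)C)/C=C\I | intermediate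
15 | (Z)-vinylchromium dichloride derived from 14 | O=C[C@]1(CO[Si](C)(C)C(C)(C)C)OC(C)(C)O[C@H]1[C@@H](O[Si](C)(C)C(C)(C)C)/C=C\[Cr](Cl)Cl | intermediate
16 | (3aS,4S,7S,7aS)-7-[(tert-butyldimethylsilyl)oxy]-3a-{[(tert-butyldimethylsilyl)oxy]methyl}-2,2-dimethyl-3a,4,7,7a-tetrahydro-1,3-benzodioxol-4-ol, product of the key step | CC(C)(C)[Si](C)(C)OC[C@@]12OC(C)(C)O[C@H]1[C@@H](O[Si](C)(C)C(C)(C)C)C=C[C@@H]2O | intermediate
17 | (3aS,4S,7S,7aS)-3a-(hydroxymethyl)-2,2-dimethyl-3a,4,7,7a-tetrahydro-1,3-benzodioxole-4,7-diol | OC[C@@]12OC(C)(C)O[C@H]1[C@@H](O)C=C[C@@H]2O | intermediate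
18 | benzoyl chloride | O=C(Cl)c1ccccc1 | starting material
19 | [(3aS,4S,7S,7aS)-4,7-bis(benzoyloxy)-2,2-dimethyl-3a,4,7,7a-tetrahydro-1,3-benzodioxol-3a-yl]methyl benzoate | O=C(OC[C@@]12OC(C)(C)O[C@H]1[C@@H](OC(=O)c3ccccc3)C=C[C@@H]2OC(=O)c2ccccc2)c1ccccc1 | intermediate
20 | [(1R,2S,5S,6S)-2,5-bis(benzoyloxy)-1,6-dihydroxycyclohex-3-en-1-yl]methyl benzoate | O=C(OC[C@]1(O)[C@@H](OC(=O)c2ccccc2)C=C[C@H](OC(=O)c2ccccc2)[C@@H]1O)c1ccccc1 | target

Total step count: 12. Longest linear sequence: 12 steps, from 1 to 20.

Steps most likely to fail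

1. Step 9. The aldehyde face may be chosen poorly or in the opposite sense, because the chromium-bound oxygen can also settle in the pseudo-equatorial site. The fallback sets out from 16, used unseparated from the C2 epimer F1. Dess–Martin periodinane in CH2Cl2 oxidises both to the enone F2. HF·pyridine in THF then removes both silyl groups to give the dihydroxy enone F3. An Evans–Saksena reduction with Me4NBH(OAc)3 in MeCN–AcOH at −20 °C follows. The boron binds to the C7 hydroxyl, which stands axial on the face opposite O1. It passes hydride to C2 through a six-membered transition state from that face, so O2 ends cis to O1. C2 is then set by a directing group and not by the ring closure. The sequence comes back to the route at 17.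

2. Step 2. The enolate may take up formaldehyde with poor or reversed facial selectivity, so that little material is able to lactonise. The fallback sets out from 2 and makes the configuration at C1 independent of the enolate face. The crude hydroxymethylation mixture contains 5, 6 and the C1 epimer F4. LiAlH4 in THF reduces all of it to the triol F5, in which C1 carries two identical CH2OH arms and is no longer a stereocentre. TEMPO (cat.) with PhI(OAc)2 in MeCN–H2O should oxidise the least hindered C5 carbinol first. Its aldehyde can form a lactol only with the cis arm, so C1 is set again by the cis ring fusion. The same reagent carries the lactol on to the lactone and the remaining arm to the acid, giving the lactone acid F6. Me3SiCHN2 in toluene–MeOH esterifies F6, and the route is rejoined at 6.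

3. Step 4. Magnesium chelation by O6 or by the C7 alkoxide may compete with the Felkin–Anh pathway and erode the facial selectivity at C5. The fallback sets out from 10 as the mixture of C5 epimers and replaces substrate control by reagent control. TBSCl and imidazole in DMF silylate only the primary hydroxyl to give the C7 mono-silyl ether F7. Dess–Martin periodinane converts it into the ynone F8. Noyori transfer hydrogenation with RuCl(p-cymene)[(R,R)-TsDPEN] in i-PrOH, the catalyst enantiomer being the one that delivers hydride to give 5S, leads to the (5S)-carbinol F9. TBSOTf and 2,6-lutidine then bring the material back to the route at 11.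

Further compounds
F1 | step 9 | C2 epimer of 16, (3aS,4R,7S,7aS) | CC(C)(C)[Si](C)(C)OC[C@@]12OC(C)(C)O[C@H]1[C@@H](O[Si](C)(C)C(C)(C)C)C=C[C@H]2O
F2 | step 9 | enone, C2 ketone of 16 | CC(C)(C)[Si](C)(C)OC[C@@]12OC(C)(C)O[C@H]1[C@@H](O[Si](C)(C)C(C)(C)C)C=CC2=O
F3 | step 9 | dihydroxy enone, O5 and O7 free | OC[C@@]12OC(C)(C)O[C@H]1[C@@H](O)C=CC2=O
F4 | step 2 | C1 epimer of 5, dimethyl (4S,5R)-4-(hydroxymethyl)-2,2-dimethyl-1,3-dioxolane-4,5-dicarboxylate | COC(=O)[C@@]1(CO)OC(C)(C)O[C@H]1C(=O)OC
F5 | step 2 | triol, [(5S)-2,2-dimethyl-1,3-dioxolane-4,4,5-triyl]trimethanol | OCC1(CO)OC(C)(C)O[C@H]1CO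
F6 | step 2 | lactone acid, (3aR,6aR)-2,2-dimethyl-6-oxotetrahydrofuro[3,4-d][1,3]dioxole-3a-carboxylic acid | OC(=O)[C@@]12COC(=O)[C@@H]1OC(C)(C)O2
F7 | step 4 | C7 mono-silyl ether of 10, both C5 epimers | COC(=O)[C@]1(CO[Si](C)(C)C(C)(C)C)OC(C)(C)O[C@H]1C(O)C#C[Si](C)(C)C
F8 | step 4 | ynone, C5 ketone | COC(=O)[C@]1(CO[Si](C)(C)C(C)(C)C)OC(C)(C)O[C@H]1C(=O)C#C[Si](C)(C)C
F9 | step 4 | (5S)-carbinol, C7 mono-silyl ether | COC(=O)[C@]1(CO[Si](C)(C)C(C)(C)C)OC(C)(C)O[C@H]1[C@@H](O)C#C[Si](C)(C)C
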